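I started from amounts: the flask held 21 mM of starting material in the first phase, and 0.950 equiv of reagent waited in the second.

    starting material + reagent in the reaction phase ⇌ product (K1 = 127 M⁻¹, k1 = 34.9 M⁻¹ h⁻¹)
    reagent in the reaction phase ⇌ reagent in the second phase, rate k2*([reagent in the reaction phase] - [reagent in the second phase]/K2) per volume of the first phase (K2 = 1.3, k2 = 5.05 h⁻¹)

starting material 21 mM; reagent in the second phase 0.950 equiv; time 15 d; volume of the second phase over the first 1.0

- in the second phase: reagent in the second phase; everything else is in the first
- charges count per volume of the first phase; a concentration in a rate is the amount of a species over the volume of its own phase; every rate counts per litre of the first phase
- the reaction counts as stopped when no species that holds the starting material changes by six tenths of a point or more over the second half of the time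
- run time (flask): 15 d

* the state of affairs at 15 d: stopped, and by what, or still going (forward and back rates have come level / it is still moving / all of the starting material has reacted)
* amount of product at 15 d, in percent of the starting material charged

I turned the question round and asked what the numbers would need for product to end above starting material. By its forward rate as charged, the reagent in the reaction phase had a half-life of 0.95 h, far shorter than the 15 d run, so I expected a balance, where forward rate over back rate is one and time drops out. With the reagent shared between the phases, the equivalents aside, that left a number 1.16: the equilibrium constant 127 M⁻¹ times the charged c(starting material), divided by one plus the partition ratio times the volume ratio. I called it the pull. The reagent was the limiting reagent, capping product at 95.0%. At balance, the product share, divided by the starting-material share times the share of reagent left in both phases, each counted against the starting material charged, equalled the pull. At these equivalents, equal shares of starting material and product needed a pull of 2.22. This flask had about half of that, so I committed to a balance with starting material ahead of product.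

The forecast read: forward and back rates have come level, with 39.3% of product, between 38.8% and 39.8%: “Relaxation therefore takes only a few hours”.

In the simulated flask at 15 d, forward and back rates have come level, and product stood at 39.3%. Its relaxation half-life at 15.0 d for the reaction step taken by itself, both directions together, was 0.772 h, short against the 15 d run, and product already stood at 39.3% after 1.50 d.

The neighbour charged with 53 mM of starting material, on the same equivalents and volumes, had a pull of 2.93, above the 2.22 needed, and the balance gave a product share of 54.4%. The simulation gave 54.3% of product against 45.7% of starting material.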